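## Analysis of the target

Positions are given in kaurane numbering; "bridge face" means the face of ring C that carries the C15–C16 bridge.

The target is a 6,7-seco-ent-kaurane. A cyclohexane (ring A: C1–C5, C10) is spiro-linked at C10 to a δ-lactone (C7, O, C20, C10, C9, C8). The lactone is fused through C8–C9 to a bicyclo[3.2.1]octane (ring C: C8, C9, C11–C14; ring D: C8, C13–C16) that carries an α-methylidene cyclopentanone (C15=O, C16=C17). There are eight stereocentres (C1, C5, C8, C9, C10, C11, C13, C14). On ring A the C1 acetate and C6 are cis to C20 and C9 is trans to them. On ring C the C9–C10 bond lies opposite the bridge while the 11- and 14-hydroxyls lie on the bridge side, so C10 and O11 are trans-diaxial. The enone is a Michael acceptor, the 14-hydroxyl is β to two carbonyls (C7, C15; retro-aldol), and three free hydroxyls sit next to an acetate and a lactone (acyl transfer). The hard parts are the contiguous C8 (quaternary)–C9–C10 (quaternary, spiro) array and five oxygenated carbons at different oxidation levels on three rings. The strategy rests on one relationship: O20 and the equatorial hydrogen on C1 are 1,3-disposed and gauche across C10. A silicon atom bound to O20 can therefore reach this C–H bond, and no other unhindered one, and close a five-membered oxasilolane. The C1 oxygen can thus be left out until the 1-deoxy skeleton, built from an ordinary cyclogeranyl ring A, is complete.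

## Retrosynthetic reasoning

**End game (49 back to 43).** The enone, the lactone and the free hydroxyls are installed last, because each would interfere with a hydrosilane and an iridium catalyst. Target 49 comes from 48 by desilylation. The C15 carbonyl comes from allylic oxidation of the methylidene compound 46. The C16=C17 bond is cut back to ketone 45. The lactone C7–O20 bond is cut back to lactol 44, which forms when the two dioxolanes and the temporary C20 silyl ether of 43 are removed together. Keeping C7 at the aldehyde level decides which of the two neopentyl CH2O groups (C7 or C20) becomes the carbonyl.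

**C1–O bond (43 back to 37 + 38).** Acetate 43 comes from 1,20-diol 41. The C1–O bond of 41 is traced to the C1–Si bond of oxasilolane 40, and that bond is cut to alcohol 37 and diethylsilane 38. This is the only place where the C1 oxygen enters. The cut is made here because the C20 hydroxyl is the one group placed to deliver silicon to C1. The forward step must pick one secondary C–H bond in a molecule full of others and set the C1 configuration. In 37 only O20 is free; O6 carries a tert-butyldiphenylsilyl group in place of the tert-butyldimethylsilyl group of the planning structure, so that O20 can be unveiled selectively.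

**C11 and C16 (37 back to 27).** The 11-hydroxyl of 37 is on the bridge face, trans to C10, and cannot be delivered from C20. It is therefore traced through ketone 34 to the epimeric alcohol 33 and to lactone 32. The C11–O bond is cut by retro-iodolactonisation (29, 28) to the γ,δ-unsaturated acid 27. The ring size fixes oxygen at C11 and not at C12. The C16 dioxolane of 32 is traced through ketone 31 to the methylidene group, which is cleaved once it is the only alkene left (29).

**C9–C10 bond (27 back to 23 + 11).** The bond between the two most crowded carbons is cut by a retro-Ireland–Claisen step to ester 24. An intramolecular six-centre process tolerates the crowding. Both new centres follow from existing ones: C9 from the C12 oxygen (suprafacial), C10 from the C5 substituent of ring A. Ester 24 is cut at the C12–O bond to allylic alcohol 23 and ring A acid 11. The esterification must invert C12, because hydride reduction gives the endo alcohol and the rearrangement needs the exo ester.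

**Bicyclic alcohol (23 back to 12 + 14).** Diol 20 comes from enedione 19 by reduction, and 19 from dione 18 by dehydrogenation. Ring D is opened at C13–C16, giving bromoallyl dione 17. In 17, C13 is the only acidic carbon, so the ring closure has no regiochemical choice. The quaternary C8 is disconnected at C8–C15 (2,3-dibromopropene 14) and at C8–C7 (formylation of 3-ethoxycyclohex-2-en-1-one 12). This brings C7 in at the aldehyde level and C12 and C14 as carbonyls. A 1,3-dioxygenated six-membered ring is needed, so 12 is used rather than a 1,4-dioxygenated ring. The racemate is resolved at 20, the first intermediate with a secondary alcohol.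

**Ring A acid (11 back to 1).** The carboxyl carbon C20 is traced to the exocyclic methylidene of 8 (hydroboration, oxidation). The ring is opened at C4–C5 to epoxide 2 of geranyl acetate 1. A radical epoxy-olefin cyclisation gives the exocyclic alkene directly and passes the epoxide configuration to C5. The extra C3 hydroxyl (4) is removed (5, 6).

## Alternatives that were turned down

**Alternative 1:** ring A and the spiro centre are made last, by cutting C1–C10 and O–C20 together.
- Forward key step: a nitrile oxide at C1 adds across a C10=C20 1,1-disubstituted alkene and gives the ring-A-fused isoxazoline A1.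
- For it: one step makes ring A, the quaternary C10 and the C1/C20 oxygen pattern. No C–H functionalisation is needed and the 1,3-relationship is guaranteed. On this point it is stronger than the chosen route.
- Against it: the C10 configuration must be induced across a flexible tether by C5 and the crowded C9 substituent in one kinetically controlled cycloaddition. The C1 ketone freed on N–O cleavage must be reduced to the equatorial alcohol next to a quaternary carbon. The N–O cleavage must spare the methylidene of A1. The chain with C5 next to quaternary C4 must be built linearly on the bicycle and joined to C9 by a bond formation no easier than the Claisen step.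
- Comparison: step count is similar. The stereochemical risk moves from a tether-enforced C1 centre to an unenforced quaternary C10. The chosen route offers convergence with a cheap cyclogeranyl ring A, and a C10 centre set by a sigmatropic shift with two independent facial controls.

**Alternative 2:** ring C is made by a Diels–Alder reaction, cutting C8–C14 and C9–C11.
- Forward key step: the C8=C9 bond of a spiro-fused unsaturated δ-lactone, activated by the lactone carbonyl and a C8 acetyl group, adds to a diene with silyloxy groups at both termini and gives cyclohexene A2.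
- For it: it is highly convergent and sets C8, C9, C11 and C14 at once. Both ring-C oxygens arrive on the right carbons and cis to each other, which avoids the iodolactonisation, oxidation and reduction sequence the chosen route needs at C11. On this point it is stronger.
- Against it: C9 of the dienophile bears the quaternary spiro carbon and C8 becomes quaternary, so the alkene is a very hindered dienophile, and the electron-rich diene is fragile. Facial selectivity must come from ring A alone. The endo/exo placement of two different acceptor groups decides C11 and C14 relative to C8. Ring D must still be closed from the acetyl group onto C13, which in A2 is an alkene carbon and not an enolate position, and C17 added. Ring A must carry the C1 oxygen from the start.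
- Comparison: it could be shorter, but it depends on a sterically mismatched cycloaddition. The chosen route builds the same C8–C9–C10 array by enolate alkylation and an intramolecular rearrangement, both tolerant of crowding.

**Alternative 3:** the C8–C9 bond is made across a ring.
- Forward key step: zerovalent palladium ionises an allylic carbonate at C9 inside a ten-membered keto lactone, and the C8 enolate of the β-keto lactone closes onto C9 to give A3 with a C11=C12 alkene.
- For it: the most hindered bond is made intramolecularly by a soft, doubly stabilised nucleophile without strong base. The lactone is present from the start, so no acetal and lactol steps are needed at C7. In redox economy at C7 it is stronger than the chosen route.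
- Against it: the ten-membered lactone must be closed through the neopentyl O20 or an equally hindered site. The allyl complex can be attacked at C9 or C12 and from either face, and the outcome depends on the macrocycle conformation. The 11-hydroxyl must still be put on the bridge face of the C11=C12 alkene, the same problem the chosen route has. Ring A again needs the C1 oxygen early.
- Comparison: it needs more steps before the key event, and C8 and C9 rest on a conformational guess. The chosen route fixes C9 by suprafacial transfer from a C12 oxygen of known configuration.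

Key step: step 29

Remark on the chemistry: compounds 15–20 are racemic and are drawn as the enantiomer that step 15 selects. C10 in 9–11 and 24 is drawn as the expected cis epimer and is erased in step 19. C15 in 47 and the lactol carbon in 44 are left undefined and converge in the next step. The sense of the epoxidation (step 1) and of the enzymatic acylation (step 15) is assigned from the usual spiro transition-state model and the empirical size rule for secondary alcohols; if either were reversed, the enantiomeric ketone catalyst or the unreacted alcohol would be used.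

## Route

Step 1
Reactants: 1 geranyl acetate
Product: 2 (2E)-5-[(2R)-3,3-dimethyloxiran-2-yl]-3-methylpent-2-en-1-yl acetate
Conditions: 1,2:4,5-di-O-isopropylidene-β-D-erythro-hexo-2,3-diulo-2,6-pyranose (0.3 equiv), KHSO5 (as 2KHSO5·KHSO4·K2SO4), K2CO3, Bu4NHSO4, MeCN/CH2(OMe)2/aq. Na2B4O7, 0 °C
Reagents that add atoms: potassium peroxymonosulfate, [K+].[O-]S(=O)(=O)OO
Why: Shi epoxidation; the electrophilic chiral dioxirane should attack the electron-rich 6,7-alkene and leave the 2,3-alkene, which the allylic acetate deactivates. The spiro transition state of the D-fructose-derived ketone should give the (R)-epoxide.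

Step 2
Reactants: 2 (R)-6,7-epoxygeranyl acetate
Product: 4 [(1S,3R)-3-hydroxy-2,2-dimethyl-6-methylidenecyclohexyl]methyl acetate, via trimethylsilyl ether 3 (not isolated)
Conditions: Cp2TiCl2 (0.2 equiv), Mn, Me3SiCl, 2,4,6-collidine, THF, rt; then 1 M HCl, THF, 0 °C
Reagents that add atoms: none
Why: Radical epoxy-olefin cyclisation; Cp2TiCl (trivalent titanium, from Cp2TiCl2 and Mn) opens the epoxide to the tertiary radical, which closes 6-endo onto the 2,3-alkene through a chair with the titanoxy and acetoxymethyl groups equatorial, so C5 follows from the epoxide centre. Capture of the new tertiary radical by a second Cp2TiCl and β-hydride loss should give the exocyclic alkene.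

Step 3
Reactants: 4 hydroxy acetate
Product: 5 O-phenyl thionocarbonate of 4 at the secondary hydroxyl
Conditions: PhOC(S)Cl, pyridine, 4-(dimethylamino)pyridine (cat.), CH2Cl2, rt
Reagents that add atoms: O-phenyl chlorothionoformate, S=C(Cl)Oc1ccccc1
Why: Acylation of the hindered secondary alcohol gives the radical precursor for Barton–McCombie deoxygenation.

Step 4
Reactants: 5 thionocarbonate
Product: 6 [(1R)-2,2-dimethyl-6-methylidenecyclohexyl]methyl acetate
Conditions: Bu3SnH, azobisisobutyronitrile (cat.), toluene, 100 °C
Reagents that add atoms: none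
Why: Barton–McCombie deoxygenation; the stannyl radical adds to C=S, fragmentation gives the secondary C3 radical, and Bu3SnH reduces it. The methylidene group cannot be reached through a favourable ring size.

Step 5
Reactants: 6 (R)-γ-cyclogeranyl acetate
Product: 7 [(1R)-2,2-dimethyl-6-methylidenecyclohexyl]methanol
Conditions: K2CO3, MeOH, rt
Reagents that add atoms: none
Why: Base-catalysed transesterification removes the acetate, which would not survive the later ester enolate chemistry.

Step 6
Reactants: 7 (R)-γ-cyclogeraniol
Product: 8 tert-butyl{[(1R)-2,2-dimethyl-6-methylidenecyclohexyl]methoxy}diphenylsilane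
Conditions: t-BuPh2SiCl, imidazole, DMF, rt
Reagents that add atoms: tert-butyl(chloro)diphenylsilane, CC(C)(C)[Si](Cl)(c1ccccc1)c1ccccc1
Why: Silylation of the primary alcohol; the tert-butyldiphenylsilyl group is chosen because it should outlast base, hydride, radical and ozone steps and the later selective cleavage of a primary tert-butyldimethylsilyl ether (step 28).

Step 7
Reactants: 8 silyl ether
Product: 10 [(1S,2S)-2-(tert-butyldiphenylsilyloxymethyl)-3,3-dimethylcyclohexyl]methanol, via B-alkyl-9-borabicyclononane 9 (not isolated)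
Conditions: 9-BBN, THF, 0 °C to rt; then NaOH, H2O2, 0 °C
Reagents that add atoms: hydrogen peroxide, OO
Why: Hydroboration–oxidation; boron adds to the terminal carbon of the 1,1-disubstituted alkene, which turns C20 into a primary alcohol. Addition anti to the C5 substituent should give mainly the cis C10 epimer, a centre that is erased in step 19.

Step 8
Reactants: 10 primary alcohol
Product: 11 (1S,2S)-2-(tert-butyldiphenylsilyloxymethyl)-3,3-dimethylcyclohexane-1-carboxylic acid (ring A acid)
Conditions: 2,2,6,6-tetramethylpiperidin-1-oxyl (0.2 equiv), PhI(OAc)2, MeCN/H2O, rt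
Reagents that add atoms: water, O
Why: Oxoammonium oxidation of the primary alcohol through the aldehyde hydrate to the acid; silyl ether and quaternary carbon are inert.

Step 9
Reactants: 12 3-ethoxycyclohex-2-en-1-one
Product: 13 4-ethoxy-2-oxocyclohex-3-ene-1-carbaldehyde (enolised)
Conditions: LiN(i-Pr)2, THF, −78 °C; HCO2CH2CF3; aq. NH4Cl
Reagents that add atoms: 2,2,2-trifluoroethyl formate, O=COCC(F)(F)F
Why: Claisen formylation of the kinetic α′-enolate of the vinylogous ester (Stork–Danheiser deprotonation) brings in C7 at the aldehyde level on the future C8.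

Step 10
Reactants: 13 formyl ketone; 14 2,3-dibromoprop-1-ene
Product: 15 rac-1-(2-bromoprop-2-en-1-yl)-4-ethoxy-2-oxocyclohex-3-ene-1-carbaldehyde
Conditions: K2CO3, acetone, 50 °C
Reagents that add atoms: none
Why: C-alkylation of the stabilised formyl ketone enolate by the allylic bromide (SN2) should create the quaternary C8 with the C15–C16 unit; the vinyl bromide is inert here.

Step 11
Reactants: 15 keto aldehyde
Product: 17 rac-4-(2-bromoprop-2-en-1-yl)-4-(1,3-dioxolan-2-yl)cyclohexane-1,3-dione, via dioxolane vinylogous ester 16 (not isolated)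
Conditions: HOCH2CH2OH, pyridinium p-toluenesulfonate, benzene, reflux (−H2O); then LiOH, THF/H2O, 50 °C; 1 M HCl to pH 4, 0 °C
Reagents that add atoms: ethylene glycol, OCCO; water, O
Why: Acetalisation masks C7 and removes the retro-Claisen-prone β-keto aldehyde. Hydroxide then cleaves the vinylogous ester by addition–elimination to the dione enolate, conditions under which the dioxolane is stable.

Step 12
Reactants: 17 bromoallyl dione
Product: 18 rac-5-(1,3-dioxolan-2-yl)-7-methylidenebicyclo[3.2.1]octane-2,8-dione
Conditions: Pd(PPh3)4 (5 mol %), K3PO4, THF, 70 °C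
Reagents that add atoms: none
Why: Palladium-catalysed intramolecular α-alkenylation of a 1,3-dicarbonyl; zerovalent palladium inserts into the vinyl C–Br bond, the dione enolate binds through C13 (the only acidic carbon) and C–C reductive elimination closes ring D. The bridge can only form with C15 and C16 on the same face, so C13 follows from C8.

Step 13
Reactants: 18 bicyclic dione
Product: 19 rac-5-(1,3-dioxolan-2-yl)-7-methylidenebicyclo[3.2.1]oct-3-ene-2,8-dione
Conditions: 2-iodoxybenzoic acid, DMSO, 70 °C
Reagents that add atoms: none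
Why: 2-Iodoxybenzoic acid dehydrogenation through the enol; the C12 ketone can enolise only towards C11 (C13 is a bridgehead and C14 has no enolisable neighbour), so only the C9=C11 enone can form.

Step 14
Reactants: 19 enedione
Product: 20 rac-5-(1,3-dioxolan-2-yl)-7-methylidenebicyclo[3.2.1]oct-3-ene-2,8-diol (12-OH on the bridge face; 14-OH towards the C15–C16 bridge)
Conditions: NaBH4, CeCl3·7H2O, MeOH, −78 °C
Reagents that add atoms: none
Why: Luche 1,2-reduction. At C12 hydride should enter from the open face opposite the bridge and give the endo alcohol. At C14 it should enter over the flat, fully sp2 three-carbon bridge (axial attack on ring C) and place the hydroxyl towards the C15–C16 bridge, which is also the more stable, equatorial position on ring C.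

Step 15
Reactants: 20 racemic diol
Product: 21 12-O-acetate of the enantiomer of 20 that has the target configuration at C8
Conditions: immobilised Candida antarctica lipase B, vinyl acetate, t-BuOMe, 30 °C, to about half conversion; chromatography
Reagents that add atoms: vinyl acetate, C=COC(C)=O
Why: Lipase-catalysed kinetic resolution of a secondary allylic alcohol. With the bridgehead C13 as the large and the alkene carbon C11 as the medium substituent, the empirical rule predicts that the required enantiomer is acylated faster; the hindered 14-hydroxyl is not touched and the other enantiomer stays as the diol.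

Step 16
Reactants: 21 monoacetate
Product: 22 14-O-tert-butyldimethylsilyl ether of 21
Conditions: t-BuMe2SiOTf, 2,6-lutidine, CH2Cl2, −20 °C
Reagents that add atoms: tert-butyldimethylsilyl triflate, CC(C)(C)[Si](C)(C)OS(=O)(=O)C(F)(F)F
Why: Silylation of the hindered bridging alcohol with the reactive triflate; the acetate keeps O12 apart.

Step 17
Reactants: 22 silyl ether acetate
Product: 23 allylic alcohol with 12-OH on the bridge face and 14-O-silyl
Conditions: K2CO3, MeOH, 0 °C
Reagents that add atoms: none
Why: Methanolysis frees only the allylic hydroxyl for the coupling.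

Step 18
Reactants: 23 allylic alcohol; 11 ring A acid
Product: 24 ester of 11 with O12 of 23, C12 inverted (oxygen opposite the bridge)
Conditions: PPh3, diisopropyl azodicarboxylate, toluene, 0 °C to rt
Reagents that add atoms: none
Why: Mitsunobu esterification; the carboxylate displaces the alkoxyphosphonium at C12 from the open face with inversion, which turns the endo alcohol into the exo ester that the rearrangement needs.

Step 19
Reactants: 24 allylic ester
Product: 27 γ,δ-unsaturated acid with the C9–C10 bond and a C11=C12 alkene, via silyl ketene acetal 25 (not isolated), via trimethylsilyl ester 26 (not isolated)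
Conditions: LiN(i-Pr)2, Me3SiCl/Et3N, THF, −78 °C to 60 °C; then aq. NaHCO3/MeOH, rt; citric acid to pH 4
Reagents that add atoms: none
Why: Ireland–Claisen rearrangement; the shift is suprafacial, so the C9–C10 bond forms on the face of ring C that carried the C12 oxygen (opposite the bridge), and on ring A on the face away from the C5 silyloxymethyl group. C9 and C10 are thus set by the two fragments independently, whichever ketene acetal geometry (and so chair or boat) is used.

Step 20
Reactants: 27 unsaturated acid
Product: 28 iodolactone (C20 carbonyl, O on C11 cis to C10, iodine on C12 on the bridge face)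
Conditions: I2, NaHCO3, MeCN, 0 °C, dark
Reagents that add atoms: iodine, II
Why: Iodolactonisation; the carboxylate attacks C11 from the face on which C10 sits (five-membered, cis-fused lactone) anti to iodine on C12, which places oxygen on C11 and not C12. The methylidene cannot be reached through a favourable ring size and its iodonium ion reverts.

Step 21
Reactants: 28 iodolactone
Product: 29 lactone with C12 as CH2
Conditions: Bu3SnH, azobisisobutyronitrile (cat.), benzene, 80 °C
Reagents that add atoms: none
Why: Radical dehalogenation; the secondary C12 radical has no alkene within reach of a five- or six-membered closure.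

Step 22
Reactants: 29 lactone
Product: 31 C16 ketone, via secondary ozonide 30 (not isolated)
Conditions: O3, CH2Cl2, −78 °C; then Me2S, −78 °C to rt
Reagents that add atoms: ozone, [O-][O+]=O
Why: Ozonolysis; the methylidene is now the only alkene, so cleavage to the cyclopentanone is clean.

Step 23
Reactants: 31 keto lactone
Product: 32 lactone with C7 and C16 as dioxolanes
Conditions: HOCH2CH2OH, pyridinium p-toluenesulfonate, benzene, reflux (−H2O)
Reagents that add atoms: ethylene glycol, OCCO
Why: Ketalisation of the cyclopentanone under mild acid that the silyl ethers and the lactone tolerate; C16 is now masked for the hydride and iridium steps.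

Step 24
Reactants: 32 lactone
Product: 33 11,20-diol with 11-OH opposite the bridge (11-epimer of the target pattern)
Conditions: LiAlH4, THF, 0 °C to rt
Reagents that add atoms: none
Why: Hydride reduction of the lactone brings C20 to the alcohol level and frees O11.

Step 25
Reactants: 33 diol
Product: 34 C11 ketone with free C20 hydroxyl
Conditions: NaOCl (aq), AcOH, MeCN, 0 °C
Reagents that add atoms: none
Why: Stevens oxidation; hypochlorous acid in acetic acid oxidises secondary alcohols much faster than primary ones, so only O11 is oxidised. Oxidising C20 first would lead through the lactol back to a lactone.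

Step 26
Reactants: 34 hydroxy ketone
Product: 35 11,20-diol with 11-OH on the bridge face
Conditions: Li(s-Bu)3BH, THF, −78 °C; aq. NH4Cl
Reagents that add atoms: none
Why: Hydride reduction under steric approach control; the bridge face of the C11 carbonyl is blocked by the C15–C16 bridge and its dioxolane, so the bulky borohydride should add from the other face and leave the hydroxyl axial, on the bridge face and trans to C10.

Step 27
Reactants: 35 diol
Product: 36 11,20-bis(tert-butyldimethylsilyl) ether
Conditions: t-BuMe2SiOTf, 2,6-lutidine, CH2Cl2, 0 °C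
Reagents that add atoms: tert-butyldimethylsilyl triflate, CC(C)(C)[Si](C)(C)OS(=O)(=O)C(F)(F)F
Why: Exhaustive silylation; the axial O11 can only be protected with the triflate, which also silylates O20.

Step 28
Reactants: 36 bis-silyl ether
Product: 37 1-deoxy C20 alcohol (C7 and C16 dioxolanes; O6 tert-butyldiphenylsilyl; O11 and O14 tert-butyldimethylsilyl)
Conditions: HF·pyridine, pyridine, THF, 0 °C
Reagents that add atoms: none
Why: Selective desilylation; the primary tert-butyldimethylsilyl ether at C20 should cleave faster than the two hindered secondary ones and the bulkier primary tert-butyldiphenylsilyl ether, which frees the directing hydroxyl.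

Step 29
Reactants: 37 C20 alcohol; 38 diethylsilane
Product: 40 C1–C20 oxasilolane, via diethylhydrosilyl ether 39 (not isolated)
Conditions: [Ir(cod)OMe]2 (0.5 mol %), THF, rt; evaporation; then [Ir(cod)OMe]2 (2 mol %), 3,4,7,8-tetramethyl-1,10-phenanthroline (5 mol %), norbornene (1.5 equiv), THF, 100 °C
Reagents that add atoms: none
Why: Hydroxyl-directed, iridium-catalysed dehydrogenative C–H silylation. [Ir(cod)OMe]2 first couples the C20 hydroxyl with Et2SiH2 (loss of H2) to give 39; with the phenanthroline ligand the Si–H bond adds to iridium, norbornene takes up the hydrogen, the iridium silyl cleaves the C1–H bond through a six-membered metallacycle and C–Si reductive elimination releases 40. The closest known reaction type is the directed silylation of secondary γ C–H bonds of alcohols to oxasilolanes. The ring closes as a five-membered oxasilolane, cis-fused to ring A along C1–C10, with the Si–C1 bond formed last. The new C1 centre is set by the tether: C20 is axial on C10, only the equatorial C1–H is gauche to it, and silicon takes its place with retention, so the later C1–O bond is cis to C20. The step needs C1 over the other γ carbons C5 and C9 and over more remote positions: C5–H and C9–H are tertiary and C5–H is anti to C20, while C6 and the ring C carbons would need rings of six or more atoms. Chemoselectivity is secured because 37 has no free hydroxyl other than O20, no alkene and no carbonyl.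

Step 30
Reactants: 40 oxasilolane
Product: 41 1,20-diol (1-OH cis to C20)
Conditions: H2O2 (30 % aq), KHCO3, THF/MeOH, 50 °C
Reagents that add atoms: hydrogen peroxide, OO
Why: Tamao–Fleming oxidation; the alkoxysilane is activated by base, and migration of C1 from silicon to oxygen proceeds with retention.

Step 31
Reactants: 41 1,20-diol
Product: 43 C1 acetate with C20 triethylsilyl ether, via C20 triethylsilyl ether 42 (not isolated)
Conditions: Et3SiCl, imidazole, CH2Cl2, −20 °C; then Ac2O, 4-(dimethylamino)pyridine, pyridine, rt
Reagents that add atoms: chlorotriethylsilane, CC[Si](Cl)(CC)CC; acetic anhydride, CC(=O)OC(C)=O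
Why: The primary hydroxyl is silylated faster than the secondary one, and acylation then puts the acetate on O1 only; the labile triethylsilyl group keeps O20 for the lactone.

Step 32
Reactants: 43 acetate
Product: 44 lactol (C7 hemiacetal with O20) with C16 ketone
Conditions: 2 M HCl, THF, rt
Reagents that add atoms: water, O
Why: Acid hydrolysis removes both dioxolanes and the triethylsilyl ether; the C7 aldehyde is trapped by O20 as the six-membered lactol, which decides the direction of the lactone. The hindered secondary silyl ethers and the tert-butyldiphenylsilyl ether should persist.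

Step 33
Reactants: 44 lactol
Product: 45 δ-lactone with C16 ketone
Conditions: Pr4N[RuO4] (5 mol %), N-methylmorpholine N-oxide, 4 Å MS, CH2Cl2, rt
Reagents that add atoms: none
Why: Ley–Griffith oxidation of the lactol to the lactone; no other free hydroxyl is present.

Step 34
Reactants: 45 keto lactone
Product: 46 16-methylidene lactone
Conditions: Zn, CH2Br2, TiCl4, THF/CH2Cl2, 0 °C to rt
Reagents that add atoms: dibromomethane, BrCBr
Why: Lombardo methylenation; the non-basic zinc–titanium methylene reagent converts ketones and leaves lactone, acetate and silyl ethers alone, and it does not enolise the hindered cyclopentanone.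

Step 35
Reactants: 46 methylidene compound
Product: 47 15-hydroxy-16-methylidene compound
Conditions: SeO2 (0.5 equiv), t-BuOOH, CH2Cl2, rt
Reagents that add atoms: tert-butyl hydroperoxide, CC(C)(C)OO
Why: Allylic oxidation by ene reaction and [2,3]-shift; C15 is the only allylic position that can react (C13 is a bridgehead), and the C15 configuration is irrelevant.

Step 36
Reactants: 47 allylic alcohol
Product: 48 15-oxo-16-methylidene compound (O6, O11, O14 silylated)
Conditions: Dess–Martin periodinane, NaHCO3, CH2Cl2, 0 °C
Reagents that add atoms: none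
Why: Mild oxidation of the allylic alcohol gives the α-methylidene ketone without basic conditions that would threaten the acetate or cause conjugate addition.

Step 37
Reactants: 48 silylated enone
Product: 49 CNP0225182.1
Conditions: HF·pyridine, THF, 0 °C to rt
Reagents that add atoms: none
Why: Global desilylation under acidic fluoride conditions, which should avoid retro-aldol cleavage at C14 and acyl migration.

## Compound list

1 | geranyl acetate, (2E)-3,7-dimethylocta-2,6-dien-1-yl acetate | CC(C)=CCC/C(C)=C/COC(C)=O | starting material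
2 | (2E)-5-[(2R)-3,3-dimethyloxiran-2-yl]-3-methylpent-2-en-1-yl acetate | CC1(C)O[C@@H]1CC/C(C)=C/COC(C)=O | intermediate
3 | [(1S,3R)-2,2-dimethyl-6-methylidene-3-(trimethylsilyloxy)cyclohexyl]methyl acetate | C=C1CC[C@@H](O[Si](C)(C)C)C(C)(C)[C@H]1COC(C)=O | intermediate
4 | [(1S,3R)-3-hydroxy-2,2-dimethyl-6-methylidenecyclohexyl]methyl acetate | C=C1CC[C@@H](O)C(C)(C)[C@H]1COC(C)=O | intermediate
5 | [(1S,3R)-2,2-dimethyl-6-methylidene-3-(phenoxycarbonothioyloxy)cyclohexyl]methyl acetate | C=C1CC[C@@H](OC(=S)Oc2ccccc2)C(C)(C)[C@H]1COC(C)=O | intermediate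
6 | [(1R)-2,2-dimethyl-6-methylidenecyclohexyl]methyl acetate | C=C1CCCC(C)(C)[C@H]1COC(C)=O | intermediate
7 | [(1R)-2,2-dimethyl-6-methylidenecyclohexyl]methanol | C=C1CCCC(C)(C)[C@H]1CO | intermediate
8 | tert-butyl{[(1R)-2,2-dimethyl-6-methylidenecyclohexyl]methoxy}diphenylsilane | C=C1CCCC(C)(C)[C@H]1CO[Si](c1ccccc1)(c1ccccc1)C(C)(C)C | intermediate
9 | 9-{[(1S,2S)-2-(tert-butyldiphenylsilyloxymethyl)-3,3-dimethylcyclohexyl]methyl}-9-borabicyclo[3.3.1]nonane | C(B1C2CCCC1CCC2)[C@H]1CCCC(C)(C)[C@H]1CO[Si](c1ccccc1)(c1ccccc1)C(C)(C)C | intermediate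
10 | [(1S,2S)-2-(tert-butyldiphenylsilyloxymethyl)-3,3-dimethylcyclohexyl]methanol (cis) | OC[C@H]1CCCC(C)(C)[C@H]1CO[Si](c1ccccc1)(c1ccccc1)C(C)(C)C | intermediate
11 | (1S,2S)-2-(tert-butyldiphenylsilyloxymethyl)-3,3-dimethylcyclohexane-1-carboxylic acid (ring A acid, cis) | OC(=O)[C@H]1CCCC(C)(C)[C@H]1CO[Si](c1ccccc1)(c1ccccc1)C(C)(C)C | intermediate
12 | 3-ethoxycyclohex-2-en-1-one | CCOC1=CC(=O)CCC1 | starting material
13 | 4-ethoxy-2-oxocyclohex-3-ene-1-carbaldehyde (enolised) | CCOC1=CC(=O)C(C=O)CC1 | intermediate
14 | 2,3-dibromoprop-1-ene | C=C(Br)CBr | starting material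
15 | rac-1-(2-bromoprop-2-en-1-yl)-4-ethoxy-2-oxocyclohex-3-ene-1-carbaldehyde | CCOC1=CC(=O)[C@](CC(Br)=C)(C=O)CC1 | intermediate
16 | rac-6-(2-bromoprop-2-en-1-yl)-6-(1,3-dioxolan-2-yl)-3-ethoxycyclohex-2-en-1-one | CCOC1=CC(=O)[C@](CC(Br)=C)(C2OCCO2)CC1 | intermediate
17 | rac-4-(2-bromoprop-2-en-1-yl)-4-(1,3-dioxolan-2-yl)cyclohexane-1,3-dione | C=C(Br)C[C@@]1(C2OCCO2)CCC(=O)CC1=O | intermediate
18 | rac-5-(1,3-dioxolan-2-yl)-7-methylidenebicyclo[3.2.1]octane-2,8-dione | C=C1C[C@@]2(C3OCCO3)CCC(=O)[C@@H]1C2=O | intermediate
19 | rac-5-(1,3-dioxolan-2-yl)-7-methylidenebicyclo[3.2.1]oct-3-ene-2,8-dione | C=C1C[C@@]2(C3OCCO3)C=CC(=O)[C@@H]1C2=O | intermediate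
20 | rac-5-(1,3-dioxolan-2-yl)-7-methylidenebicyclo[3.2.1]oct-3-ene-2,8-diol, 2-OH on the face of the C6–C7 bridge, 8-OH towards that bridge | C=C1C[C@@]2(C3OCCO3)C=C[C@@H](O)[C@@H]1[C@H]2O | intermediate
21 | 2-O-acetate of the enantiomer of 20 with the target configuration at the quaternary carbon | C=C1C[C@@]2(C3OCCO3)C=C[C@@H](OC(C)=O)[C@@H]1[C@H]2O | intermediate
22 | 8-O-tert-butyldimethylsilyl ether of 21 | C=C1C[C@@]2(C3OCCO3)C=C[C@@H](OC(C)=O)[C@@H]1[C@H]2O[Si](C)(C)C(C)(C)C | intermediate
23 | 8-(tert-butyldimethylsilyloxy)-5-(1,3-dioxolan-2-yl)-7-methylidenebicyclo[3.2.1]oct-3-en-2-ol, single enantiomer, 2-OH on the face of the C6–C7 bridge | C=C1C[C@@]2(C3OCCO3)C=C[C@@H](O)[C@@H]1[C@H]2O[Si](C)(C)C(C)(C)C | intermediate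
24 | ester of acid 11 with O12 of 23, C12 inverted (oxygen opposite the bridge) | C=C1C[C@@]2(C3OCCO3)C=C[C@H](OC(=O)[C@H]3CCCC(C)(C)[C@H]3CO[Si](c3ccccc3)(c3ccccc3)C(C)(C)C)[C@@H]1[C@H]2O[Si](C)(C)C(C)(C)C | intermediate
25 | trimethylsilyl ketene acetal of 24 (geometry at C10=C20 undefined) | C=C1C[C@@]2(C3OCCO3)C=C[C@H](OC(O[Si](C)(C)C)=C3CCCC(C)(C)[C@H]3CO[Si](c3ccccc3)(c3ccccc3)C(C)(C)C)[C@@H]1[C@H]2O[Si](C)(C)C(C)(C)C | intermediate
26 | trimethylsilyl ester of 27 | C=C1C[C@@]2(C3OCCO3)[C@H]([C@]3(C(=O)O[Si](C)(C)C)CCCC(C)(C)[C@H]3CO[Si](c3ccccc3)(c3ccccc3)C(C)(C)C)C=C[C@@H]1[C@H]2O[Si](C)(C)C(C)(C)C | intermediate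
27 | C20 acid with C9–C10 bond (C10 opposite the bridge on C9, C9 trans to C6 on ring A), C11=C12 alkene, 16-methylidene, C7 dioxolane, 14-O-TBS, 6-O-TBDPS | C=C1C[C@@]2(C3OCCO3)[C@H]([C@]3(C(=O)O)CCCC(C)(C)[C@H]3CO[Si](c3ccccc3)(c3ccccc3)C(C)(C)C)C=C[C@@H]1[C@H]2O[Si](C)(C)C(C)(C)C | intermediate
28 | 20,11-lactone of 27 with iodine at C12 on the bridge face (O11 cis to C10) | C=C1C[C@@]2(C3OCCO3)[C@@H]3[C@@]4(CCCC(C)(C)[C@H]4CO[Si](c4ccccc4)(c4ccccc4)C(C)(C)C)C(=O)O[C@@H]3[C@@H](I)[C@@H]1[C@H]2O[Si](C)(C)C(C)(C)C | intermediate
29 | 20,11-lactone, C12 as CH2, 16-methylidene | C=C1C[C@@]2(C3OCCO3)[C@@H]3[C@@]4(CCCC(C)(C)[C@H]4CO[Si](c4ccccc4)(c4ccccc4)C(C)(C)C)C(=O)O[C@@H]3C[C@@H]1[C@H]2O[Si](C)(C)C(C)(C)C | intermediate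
30 | secondary ozonide of 29 (1,2,4-trioxolane spiro at C16) | C12(OOCO1)C[C@@]3(C4OCCO4)[C@@H]4[C@@]5(CCCC(C)(C)[C@H]5CO[Si](c5ccccc5)(c5ccccc5)C(C)(C)C)C(=O)O[C@@H]4C[C@@H]2[C@H]3O[Si](C)(C)C(C)(C)C | intermediate
31 | 20,11-lactone with C16 ketone | O=C1C[C@@]2(C3OCCO3)[C@@H]3[C@@]4(CCCC(C)(C)[C@H]4CO[Si](c4ccccc4)(c4ccccc4)C(C)(C)C)C(=O)O[C@@H]3C[C@@H]1[C@H]2O[Si](C)(C)C(C)(C)C | intermediate
32 | 20,11-lactone with C7 and C16 dioxolanes | C12(OCCO1)C[C@@]3(C4OCCO4)[C@@H]4[C@@]5(CCCC(C)(C)[C@H]5CO[Si](c5ccccc5)(c5ccccc5)C(C)(C)C)C(=O)O[C@@H]4C[C@@H]2[C@H]3O[Si](C)(C)C(C)(C)C | intermediate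
33 | 11,20-diol, 11-OH opposite the bridge (cis to C10) | C12(OCCO1)C[C@@]3(C4OCCO4)[C@H]([C@]5(CO)CCCC(C)(C)[C@H]5CO[Si](c5ccccc5)(c5ccccc5)C(C)(C)C)[C@H](O)C[C@@H]2[C@H]3O[Si](C)(C)C(C)(C)C | intermediate
34 | C11 ketone with free C20 hydroxyl | C12(OCCO1)C[C@@]3(C4OCCO4)[C@H]([C@]5(CO)CCCC(C)(C)[C@H]5CO[Si](c5ccccc5)(c5ccccc5)C(C)(C)C)C(=O)C[C@@H]2[C@H]3O[Si](C)(C)C(C)(C)C | intermediate
35 | 11,20-diol, 11-OH on the bridge face (trans to C10) | C12(OCCO1)C[C@@]3(C4OCCO4)[C@H]([C@]5(CO)CCCC(C)(C)[C@H]5CO[Si](c5ccccc5)(c5ccccc5)C(C)(C)C)[C@@H](O)C[C@@H]2[C@H]3O[Si](C)(C)C(C)(C)C | intermediate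
36 | 11,20-bis(tert-butyldimethylsilyl) ether of 35 | C12(OCCO1)C[C@@]3(C4OCCO4)[C@H]([C@]5(CO[Si](C)(C)C(C)(C)C)CCCC(C)(C)[C@H]5CO[Si](c5ccccc5)(c5ccccc5)C(C)(C)C)[C@@H](O[Si](C)(C)C(C)(C)C)C[C@@H]2[C@H]3O[Si](C)(C)C(C)(C)C | intermediate
37 | 1-deoxy C20 alcohol: C7 and C16 dioxolanes, 6-O-TBDPS, 11-O-TBS, 14-O-TBS | C12(OCCO1)C[C@@]3(C4OCCO4)[C@H]([C@]5(CO)CCCC(C)(C)[C@H]5CO[Si](c5ccccc5)(c5ccccc5)C(C)(C)C)[C@@H](O[Si](C)(C)C(C)(C)C)C[C@@H]2[C@H]3O[Si](C)(C)C(C)(C)C | intermediate
38 | diethylsilane | CC[SiH2]CC | starting material
39 | C20 diethylhydrosilyl ether of 37 | C12(OCCO1)C[C@@]3(C4OCCO4)[C@H]([C@]5(CO[SiH](CC)CC)CCCC(C)(C)[C@H]5CO[Si](c5ccccc5)(c5ccccc5)C(C)(C)C)[C@@H](O[Si](C)(C)C(C)(C)C)C[C@@H]2[C@H]3O[Si](C)(C)C(C)(C)C | intermediate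
40 | C1–C20 diethyloxasilolane (Si on C1 cis to C20) | C12(OCCO1)C[C@@]3(C4OCCO4)[C@H]([C@@]56CO[Si](CC)(CC)[C@H]6CCC(C)(C)[C@H]5CO[Si](c5ccccc5)(c5ccccc5)C(C)(C)C)[C@@H](O[Si](C)(C)C(C)(C)C)C[C@@H]2[C@H]3O[Si](C)(C)C(C)(C)C | intermediate
41 | 1,20-diol (1-OH cis to C20) | C12(OCCO1)C[C@@]3(C4OCCO4)[C@H]([C@]5(CO)[C@@H](O)CCC(C)(C)[C@H]5CO[Si](c5ccccc5)(c5ccccc5)C(C)(C)C)[C@@H](O[Si](C)(C)C(C)(C)C)C[C@@H]2[C@H]3O[Si](C)(C)C(C)(C)C | intermediate
42 | C20 triethylsilyl ether of 41 | C12(OCCO1)C[C@@]3(C4OCCO4)[C@H]([C@]5(CO[Si](CC)(CC)CC)[C@@H](O)CCC(C)(C)[C@H]5CO[Si](c5ccccc5)(c5ccccc5)C(C)(C)C)[C@@H](O[Si](C)(C)C(C)(C)C)C[C@@H]2[C@H]3O[Si](C)(C)C(C)(C)C | intermediate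
43 | C1 acetate, C20 triethylsilyl ether | C12(OCCO1)C[C@@]3(C4OCCO4)[C@H]([C@]5(CO[Si](CC)(CC)CC)[C@@H](OC(C)=O)CCC(C)(C)[C@H]5CO[Si](c5ccccc5)(c5ccccc5)C(C)(C)C)[C@@H](O[Si](C)(C)C(C)(C)C)C[C@@H]2[C@H]3O[Si](C)(C)C(C)(C)C | intermediate
44 | 7,20-lactol (C7 undefined) with C16 ketone, C1 acetate | O=C1C[C@@]23C(O)OC[C@]4([C@@H](OC(C)=O)CCC(C)(C)[C@H]4CO[Si](c4ccccc4)(c4ccccc4)C(C)(C)C)[C@@H]2[C@@H](O[Si](C)(C)C(C)(C)C)C[C@@H]1[C@H]3O[Si](C)(C)C(C)(C)C | intermediate
45 | 7,20-lactone with C16 ketone | O=C1C[C@@]23C(=O)OC[C@]4([C@@H](OC(C)=O)CCC(C)(C)[C@H]4CO[Si](c4ccccc4)(c4ccccc4)C(C)(C)C)[C@@H]2[C@@H](O[Si](C)(C)C(C)(C)C)C[C@@H]1[C@H]3O[Si](C)(C)C(C)(C)C | intermediate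
46 | 7,20-lactone with 16-methylidene | C=C1C[C@@]23C(=O)OC[C@]4([C@@H](OC(C)=O)CCC(C)(C)[C@H]4CO[Si](c4ccccc4)(c4ccccc4)C(C)(C)C)[C@@H]2[C@@H](O[Si](C)(C)C(C)(C)C)C[C@@H]1[C@H]3O[Si](C)(C)C(C)(C)C | intermediate
47 | 15-hydroxy-16-methylidene lactone (C15 undefined) | C=C1C(O)[C@@]23C(=O)OC[C@]4([C@@H](OC(C)=O)CCC(C)(C)[C@H]4CO[Si](c4ccccc4)(c4ccccc4)C(C)(C)C)[C@@H]2[C@@H](O[Si](C)(C)C(C)(C)C)C[C@@H]1[C@H]3O[Si](C)(C)C(C)(C)C | intermediate
48 | 6-O-TBDPS, 11,14-bis-O-TBS ether of the target | C=C1C(=O)[C@@]23C(=O)OC[C@]4([C@@H](OC(C)=O)CCC(C)(C)[C@H]4CO[Si](c4ccccc4)(c4ccccc4)C(C)(C)C)[C@@H]2[C@@H](O[Si](C)(C)C(C)(C)C)C[C@@H]1[C@H]3O[Si](C)(C)C(C)(C)C | intermediate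
49 | CNP0225182.1 | C=C1C(=O)[C@@]23C(=O)OC[C@]4([C@@H](OC(C)=O)CCC(C)(C)[C@H]4CO)[C@@H]2[C@@H](O)C[C@@H]1[C@H]3O | target

## Step count and least certain steps

Total: 37 steps. Longest linear sequence: 29 steps (12 to 49, steps 9–37); the ring A branch (steps 1–8) joins at step 18.

**Step 29 (key step).** The iridium silyl may fail to reach the equatorial C1–H bond beside the quaternary C10. The hydrosilyl ether would then be returned, or silylation would drift to an aryl C–H bond of the O6 silyl group or to the C6 methylene through a six-membered ring. The fallback replaces metal insertion by a radical 1,6-hydrogen transfer of Hofmann–Löffler–Freytag type, which is known for making 1,3-diols from alcohols.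
- It sets out from 37, which is converted with carbonyldiimidazole and then 2,2,2-trifluoroethylamine into the N-trifluoroethyl carbamate F1.
- N-bromination with acetyl hypobromite gives the N-bromo carbamate F2.
- Irradiation lets the amidyl radical abstract the C1 hydrogen through a seven-membered transition state and pass bromine to C1, giving bromide F3.
- Ag2CO3 promotes displacement of bromide by the carbamate oxygen; only the cis-fused ring with equatorial O1 can form, giving the cyclic imino carbonate F4.
- Aqueous acetic acid hydrolyses F4 to the cyclic carbonate F5.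
- K2CO3 in methanol opens F5, and the route is rejoined at 41.

**Step 12.** Reductive elimination from the stabilised dione enolate may be slow, so that O-alkenylation or protodebromination competes, and the non-enolisable 1,3-diketone product can be opened by base (retro-Claisen). The fallback forms the same bond by carbopalladation instead of enolate coupling. It sets out from 16: a Heck cyclisation (Pd(OAc)2, PPh3, Et3N, MeCN, 80 °C) closes C16 onto C13 of the vinylogous ester in the 5-exo mode, and β-hydride loss towards C11 gives the bicyclic enol ether F6. Mild aqueous acid hydrolyses F6, and the route is rejoined at 18.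

**Step 19.** Deprotonation of the hindered tertiary C10–H may be incomplete, or loss of the allylic carboxylate may compete at the temperature the rearrangement needs; face selectivity at C10 could also erode if one ketene acetal geometry is forced through a disfavoured arrangement. The fallback generates the ketene acetal without strong base (Reformatsky–Claisen). It sets out from 11: the dianion (LiN(i-Pr)2, 2.2 equiv) is brominated with CBr4 to the α-bromo acid F7. Mitsunobu coupling of F7 with 23 gives the bromo ester F8. Zn and Me3SiCl then give the silyl ketene acetal 25, where the route is rejoined and continues through 26 to 27.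

**Step 20.** Iodine has to sit on the hindered bridge face of C12 while the carboxylate attacks C11 from below. If this is slow, iodonium formation at the methylidene group, with participation of a dioxolane oxygen, may take over. The fallback delivers the heteroatom to C11 by syn addition from the tether.
- It sets out from 27, which LiAlH4 reduces to the primary alcohol F9.
- (HMe2Si)2NH gives the hydrodimethylsilyl ether F10.
- Pt2[(CH2=CHSiMe2)2O]3 catalyses intramolecular hydrosilylation to the six-membered oxasilinane F11, with silicon on C11 on the face of C10.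
- H2O2, KF and KHCO3 give the diol F12.
- Ozonolysis (through ozonide F13, Me2S) gives the keto diol F14.
- Ketalisation as in step 23 rejoins the route at 33.

**Step 26.** Hydride may add from the bridge face if the axial C10 substituent on C9 hinders the opposite face more than expected; this would return the 11-epimer. The fallback replaces steric approach control by internal delivery. It sets out from 34: Me4NBH(OAc)3 in MeCN/AcOH exchanges with the C20 hydroxyl, which is held on the face opposite the bridge, and delivers hydride from that face (Evans–Saksena-type directed reduction). It returns at 35 and makes no new compound.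

## Further compounds

F1 | step 29 | N-(2,2,2-trifluoroethyl)carbamate of the C20 hydroxyl of 37 | C12(OCCO1)C[C@@]3(C4OCCO4)[C@H]([C@]5(COC(=O)NCC(F)(F)F)CCCC(C)(C)[C@H]5CO[Si](c5ccccc5)(c5ccccc5)C(C)(C)C)[C@@H](O[Si](C)(C)C(C)(C)C)C[C@@H]2[C@H]3O[Si](C)(C)C(C)(C)C
F2 | step 29 | N-bromo derivative of F1 | C12(OCCO1)C[C@@]3(C4OCCO4)[C@H]([C@]5(COC(=O)N(Br)CC(F)(F)F)CCCC(C)(C)[C@H]5CO[Si](c5ccccc5)(c5ccccc5)C(C)(C)C)[C@@H](O[Si](C)(C)C(C)(C)C)C[C@@H]2[C@H]3O[Si](C)(C)C(C)(C)C
F3 | step 29 | C1 bromide of F1 (C1 undefined) | C12(OCCO1)C[C@@]3(C4OCCO4)[C@H]([C@]5(COC(=O)NCC(F)(F)F)C(Br)CCC(C)(C)[C@H]5CO[Si](c5ccccc5)(c5ccccc5)C(C)(C)C)[C@@H](O[Si](C)(C)C(C)(C)C)C[C@@H]2[C@H]3O[Si](C)(C)C(C)(C)C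
F4 | step 29 | cyclic 1,20-imino carbonate (N-trifluoroethyl), O1 cis to C20 | C12(OCCO1)C[C@@]3(C4OCCO4)[C@H]([C@@]56COC(=NCC(F)(F)F)O[C@H]6CCC(C)(C)[C@H]5CO[Si](c5ccccc5)(c5ccccc5)C(C)(C)C)[C@@H](O[Si](C)(C)C(C)(C)C)C[C@@H]2[C@H]3O[Si](C)(C)C(C)(C)C
F5 | step 29 | cyclic 1,20-carbonate | C12(OCCO1)C[C@@]3(C4OCCO4)[C@H]([C@@]56COC(=O)O[C@H]6CCC(C)(C)[C@H]5CO[Si](c5ccccc5)(c5ccccc5)C(C)(C)C)[C@@H](O[Si](C)(C)C(C)(C)C)C[C@@H]2[C@H]3O[Si](C)(C)C(C)(C)C
F6 | step 12 | rac-5-(1,3-dioxolan-2-yl)-2-ethoxy-7-methylidenebicyclo[3.2.1]oct-2-en-8-one | C=C1C[C@@]2(C3OCCO3)CC=C(OCC)[C@@H]1C2=O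
F7 | step 19 | (2S)-1-bromo-2-(tert-butyldiphenylsilyloxymethyl)-3,3-dimethylcyclohexane-1-carboxylic acid (C1 undefined) | OC(=O)C1(Br)CCCC(C)(C)[C@H]1CO[Si](c1ccccc1)(c1ccccc1)C(C)(C)C
F8 | step 19 | ester of F7 with O12 of 23, C12 inverted | C=C1C[C@@]2(C3OCCO3)C=C[C@H](OC(=O)C3(Br)CCCC(C)(C)[C@H]3CO[Si](c3ccccc3)(c3ccccc3)C(C)(C)C)[C@@H]1[C@H]2O[Si](C)(C)C(C)(C)C
F9 | step 20 | C20 primary alcohol from 27 (C11=C12 alkene, 16-methylidene) | C=C1C[C@@]2(C3OCCO3)[C@H]([C@]3(CO)CCCC(C)(C)[C@H]3CO[Si](c3ccccc3)(c3ccccc3)C(C)(C)C)C=C[C@@H]1[C@H]2O[Si](C)(C)C(C)(C)C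
F10 | step 20 | C20 hydrodimethylsilyl ether of F9 | C=C1C[C@@]2(C3OCCO3)[C@H]([C@]3(CO[SiH](C)C)CCCC(C)(C)[C@H]3CO[Si](c3ccccc3)(c3ccccc3)C(C)(C)C)C=C[C@@H]1[C@H]2O[Si](C)(C)C(C)(C)C
F11 | step 20 | oxasilinane with Si on C11 cis to C10 | C=C1C[C@@]2(C3OCCO3)[C@@H]3[C@@]4(CCCC(C)(C)[C@H]4CO[Si](c4ccccc4)(c4ccccc4)C(C)(C)C)CO[Si](C)(C)[C@@H]3C[C@@H]1[C@H]2O[Si](C)(C)C(C)(C)C
F12 | step 20 | 11,20-diol with 16-methylidene (11-OH cis to C10) | C=C1C[C@@]2(C3OCCO3)[C@H]([C@]3(CO)CCCC(C)(C)[C@H]3CO[Si](c3ccccc3)(c3ccccc3)C(C)(C)C)[C@H](O)C[C@@H]1[C@H]2O[Si](C)(C)C(C)(C)C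
F13 | step 20 | secondary ozonide of F12 | C12(OOCO1)C[C@@]3(C4OCCO4)[C@H]([C@]5(CO)CCCC(C)(C)[C@H]5CO[Si](c5ccccc5)(c5ccccc5)C(C)(C)C)[C@H](O)C[C@@H]2[C@H]3O[Si](C)(C)C(C)(C)C
F14 | step 20 | 11,20-diol with C16 ketone | O=C1C[C@@]2(C3OCCO3)[C@H]([C@]3(CO)CCCC(C)(C)[C@H]3CO[Si](c3ccccc3)(c3ccccc3)C(C)(C)C)[C@H](O)C[C@@H]1[C@H]2O[Si](C)(C)C(C)(C)C
F0 | step 26 | none | none
A1 | alternative 1 | ring A fused isoxazoline | C=C1C[C@@]2(C(=O)OC)[C@H]([C@]34CON=C3CCC(C)(C)[C@H]4CO[Si](C)(C)C(C)(C)C)[C@@H](O[Si](C)(C)C(C)(C)C)C[C@@H]1[C@H]2O[Si](C)(C)C(C)(C)C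
A2 | alternative 2 | ring C cyclohexene cycloadduct | CC(=O)[C@@]12C(=O)OC[C@]3([C@@H](OC(C)=O)CCC(C)(C)[C@H]3CO[Si](C)(C)C(C)(C)C)[C@@H]1[C@@H](O[Si](CC)(CC)CC)C=C[C@H]2O[Si](CC)(CC)CC
A3 | alternative 3 | tetracyclic keto lactone with C11=C12 alkene | C1C(=O)[C@@]23C(=O)OC[C@]4([C@@H](OC(C)=O)CCC(C)(C)[C@H]4CO[Si](C)(C)C(C)(C)C)[C@@H]2C=C[C@@H]1[C@H]3O[Si](C)(C)C(C)(C)C
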